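Trace every millimole of partner through these flasks as you would trace flow through a network, assuming that each molecule of product takes one partner.

| flask | left-handed substrate | right-handed substrate | partner | free catalyst | remark | time |
|---|---|---|---|---|---|---|
| Wednesday's | 10 mM | 10 mM | 4.8 mM | 0.25 mM | run made earlier |  |
| Monday's | 10 mM | 10 mM | 15 mM | 0.25 mM | run made earlier |  |
| epsilon | 10 mM | 10 mM | 6.00 mM | 0.25 mM |  | 2.0 d |
| beta | 10 mM | 10 mM | 20.0 mM | 0.25 mM |  | 2.0 d |

| run | time / h | left-handed product / % | right-handed product / % |
|---|---|---|---|
| Wednesday's | 4.00 | 11.4 | 0.4 |
| Wednesday's | 8.00 | 16.0 | 1.2 |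
| Wednesday's | 15.0 | 18.9 | 1.1 |
| Wednesday's | 25.0 | 19.8 | 0.8 |
| Wednesday's | 50.0 | 19.7 | 0.2 |
| Monday's | 10.0 | 32.1 | 3.7 |
| Monday's | 20.0 | 37.6 | 4.6 |
| Monday's | 30.0 | 40.3 | 4.9 |
| Monday's | 40.0 | 40.9 | 4.8 |
| Monday's | 50.0 | 41.6 | 5.3 |

(standard deviation of a reading: 0.3 percentage points)

* the winner by excess of left-handed product over right-handed product in the product; "neither" if no more than 2 percentage points parts them (epsilon / beta / neither)
* excess of left-handed product over right-handed product in the product at the end, epsilon
* excess of left-handed product over right-handed product in the product at the end, beta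

- free catalyst is single-handed; left-handed substrate and right-handed substrate are mirror images of each other, charged as a racemate, each of them at the stated concentration
- an excess is the difference of the two amounts in percent of their sum
- an excess is below zero if the other one leads

If each mirror substrate decays with its own first-order time constant under the single-handed catalyst, the time drops out of one ratio: the logarithm of the fraction of left-handed substrate unreacted over the same logarithm for the right-handed one, the selectivity factor s. Monday's last reading gives s = 15.9.

The same reading leaves a hole in the books: the two products fail to account for 5.62 mM of the 15 mM of partner, yet left-handed product gains 1.3 percentage points after 30.0 h. Wednesday's last reading leaves 0.820 mM unaccounted for. Scaling Monday's hole with the square of the partner charge predicts 0.575 mM there, and scaling with the partner charge itself predicts 1.80 mM, so the square lies nearer and I use it.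

My own books take 2.0 d as the end. I split what reaches product as Monday's did, then make one pass through s for the right-handed share.

| Entry | epsilon | beta |
|---|---|---|
| Partner charged | 6.00 mM | 20.0 mM |
| Unaccounted for | 0.899 mM | 9.99 mM |
| To both products | 5.10 mM | 10.0 mM |
| To right-handed product | 0.371 mM | 1.28 mM |
| To left-handed product | 4.73 mM | 8.72 mM |
| Excess | 85.4% | 74.3% |

My books favour epsilon by 11 points.

The forecast reasons otherwise, from “Every run stalls with partner left over”, and its numbers differ from mine. It names epsilon, with 92% (85% to 97%) for epsilon and 70% (62% to 77%) for beta.

The flasks give epsilon as the winner, with an excess of 87.4% for epsilon and 73.6% for beta.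

    partner + catalyst intermediate B → free catalyst + right-handed product (k = 104 L mol⁻¹ h⁻¹)
    partner + catalyst intermediate A → free catalyst + left-handed product (k = 3440 L mol⁻¹ h⁻¹)
    2 free catalyst ⇌ resting dimer, settled at all times (K = 1930 L mol⁻¹)
    2 partner → self-condensation product (k = 5.79 L mol⁻¹ h⁻¹)
    free catalyst + right-handed substrate ⇌ catalyst intermediate B (K = 167 L mol⁻¹, k = 20200 L mol⁻¹ h⁻¹)
    free catalyst + left-handed substrate ⇌ catalyst intermediate A (K = 140 L mol⁻¹, k = 3050 L mol⁻¹ h⁻¹)

The gap between the two flasks is due to the difference in partner: given epsilon's partner, beta stands at 87.4% instead of 73.6%. Beta ends with 11% of its left-handed substrate, and s turns its 44.7% of left-handed product into 6.58% of right-handed product, against 6.80% in the flask. A neighbour of beta, charged with 0.10 mM of free catalyst, ends at an excess of 80.5% with 33.3% of left-handed product, for which s gives 3.33% of right-handed product, against 3.59% in that flask.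

The data were generated by integration on assumed constants; noise was put on by code.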